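**Retrosynthetic overview**
- 12 ⇐ 11: the 4'-OH is carried as a benzyl ether and released last by hydrogenolysis.
- 11 ⇐ 4 + 8: ring C (the pyranone) is cut at C4a–C4 and O1–C2. C2–C3–C4 and ring B come from aroylacetate 8, and ring A comes from 4,5,6-trimethoxyresorcinol 4.
- Feature used: in ring A, C4a sits between the oxygen-bearing C5 and C8a, and C6, C7 and C8 all carry OMe. Without ring C, ring A has a mirror plane through C4a and C7, a single C–H (future C4a) and two equivalent hydroxyls (future O1 and 5-OH). No regiochemical choice arises and ring A needs no protecting group.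
- 4 ⇐ 1,2,3-trimethoxybenzene 1 (4,6-dibromination, double borylation, oxidation). 8 ⇐ acetosyringone 5 (benzylation, then carbethoxylation with diethyl carbonate 7, which supplies C4).
- Ring order: rings A and B are bought, and ring C is the only ring formed (step 6).

Key step: step 6

Remark: the target is a planar flavone with no stereogenic element, so it is achiral, its SMILES carries no stereodescriptor, and no step needs stereocontrol.

Step 1
Reactants: 1 1,2,3-trimethoxybenzene
Product: 2 1,5-dibromo-2,3,4-trimethoxybenzene
Conditions: NBS (2.1 equiv), MeCN, 0 °C → 40 °C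
Reagents that add atoms: N-bromosuccinimide, O=C1CCC(=O)N1Br
Why: Electrophilic aromatic bromination (SEAr): C4 and C6 of 1 are each ortho to one outer methoxy group and para to the other, while C5 is activated only by the twisted central methoxy group, so the first bromine should enter at C4, the second at C6, and the deactivated dibromide should resist a third.

Step 2
Reactants: 2 1,5-dibromo-2,3,4-trimethoxybenzene
Product: 3 2,2'-(4,5,6-trimethoxy-1,3-phenylene)bis(4,4,5,5-tetramethyl-1,3,2-dioxaborolane)
Conditions: B2pin2 (2.5 equiv), PdCl2(dppf) (5 mol %), KOAc (6 equiv), 1,4-dioxane, 95 °C, Ar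
Reagents that add atoms: bis(pinacolato)diboron, CC1(C)OB(OC1(C)C)B1OC(C)(C)C(C)(C)O1
Why: Miyaura borylation: each C–Br bond undergoes oxidative addition to Pd(0), acetate-assisted transmetalation with B2pin2 and reductive elimination, and the weak base KOAc keeps Suzuki coupling between boronate and remaining bromide slow.

Step 3
Reactants: 3 2,2'-(4,5,6-trimethoxy-1,3-phenylene)bis(4,4,5,5-tetramethyl-1,3,2-dioxaborolane)
Product: 4 4,5,6-trimethoxybenzene-1,3-diol
Conditions: 30% aq H2O2 (2.5 equiv), THF/aq NaHCO3 buffer, 0 °C → rt, Ar; Na2SO3 quench, degassed work-up, product used promptly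
Reagents that add atoms: hydrogen peroxide, OO
Why: Oxidative ipso-hydroxylation of an arylboronate: hydroperoxide adds to boron and the aryl group migrates from boron to oxygen, so each hydroxyl should appear exactly where a bromine stood, and the near-neutral buffer, low temperature and argon spare the electron-rich product.

Step 4
Reactants: 5 acetosyringone (1-(4-hydroxy-3,5-dimethoxyphenyl)ethanone)
Product: 6 1-[4-(benzyloxy)-3,5-dimethoxyphenyl]ethanone
Conditions: BnBr (1.2 equiv), K2CO3 (1.5 equiv), DMF, 60 °C
Reagents that add atoms: benzyl bromide, BrCc1ccccc1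
Why: Williamson ether synthesis: the acidic, para-acyl-substituted phenoxide is alkylated by the SN2-active benzyl bromide, and carbonate does not enolise the methyl ketone to any useful extent.

Step 5
Reactants: 6 1-[4-(benzyloxy)-3,5-dimethoxyphenyl]ethanone; 7 diethyl carbonate
Product: 8 ethyl 3-[4-(benzyloxy)-3,5-dimethoxyphenyl]-3-oxopropanoate
Conditions: NaH (2.5 equiv), 7 (4 equiv), THF, reflux; AcOH quench
Reagents that add atoms: none
Why: Crossed Claisen condensation (carbethoxylation): the methyl ketone enolate attacks the non-enolisable carbonate 7, irreversible deprotonation of the β-keto ester drives the equilibrium, and the benzyl and methyl ethers are inert to NaH.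

Step 6
Reactants: 4 4,5,6-trimethoxybenzene-1,3-diol; 8 ethyl 3-[4-(benzyloxy)-3,5-dimethoxyphenyl]-3-oxopropanoate
Product: 11 2-[4-(benzyloxy)-3,5-dimethoxyphenyl]-5-hydroxy-6,7,8-trimethoxy-4H-chromen-4-one, via aroylketene 9 (not isolated), via beta-diketone 10 (not isolated)
Conditions: neat melt (8, 1.5 equiv), no catalyst, Ar, open-vessel µW or metal bath, 240 °C, 10–20 min, EtOH and H2O allowed to distil (alternatively Ph2O, 250 °C)
Reagents that add atoms: none
Why: Above about 200 °C the β-keto ester 8 loses ethanol through a six-membered transition state to give aroylketene 9, whose ketene carbon is by far the strongest electrophile in the melt. Capture by 4 at oxygen is reversible at this temperature, whereas attack by C2 of 4 (ortho to both hydroxyls, para to the C5 methoxy group) forms C4a–C4 irreversibly, because rearomatisation gives diketone 10 with its aryl ketone held between two hydrogen-bonding hydroxyls. One of these hydroxyls then adds to the aroyl carbonyl in a 6-exo-trig closure that forms O1–C2, and loss of water from the hemiketal delivers the aromatic 4H-pyran-4-one, ring C, the only ring made in the route. The closest known reaction type is the Mentzer pyrone synthesis, the catalyst-free thermal or microwave condensation of phloroglucinol-type phenols with aroylacetates to 5-hydroxyflavones. The step needs chemoselectivity for the flavone over the Pechmann 4-arylcoumarin, which the absence of acid and the poor electrophilicity of the donor-substituted aryl ketone towards the arene should secure; regioselectivity is not at stake because 4 has one C–H and two mirror-related hydroxyls, so either closure gives 11 and the spare hydroxyl becomes the chelated 5-OH. No stereocentre is formed, and the benzyl and methyl ethers should tolerate the short heating.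

Step 7
Reactants: 11 2-[4-(benzyloxy)-3,5-dimethoxyphenyl]-5-hydroxy-6,7,8-trimethoxy-4H-chromen-4-one
Product: 12 5,4'-dihydroxy-6,7,8,3',5'-pentamethoxyflavone
Conditions: H2 (1 atm), 10% Pd/C, THF–MeOH, rt, stopped at consumption of 11
Reagents that add atoms: none
Why: Catalytic hydrogenolysis of a benzyl aryl ether: the benzylic C–O bond should be cleaved on palladium at ambient pressure well before the vinylogous-ester C2=C3 bond of the chelated flavone reacts, and the aryl methyl ethers are inert.

**Compound list**
1 | 1,2,3-trimethoxybenzene | COc1cccc(OC)c1OC | starting material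
2 | 1,5-dibromo-2,3,4-trimethoxybenzene | COc1c(Br)cc(Br)c(OC)c1OC | intermediate
3 | 2,2'-(4,5,6-trimethoxy-1,3-phenylene)bis(4,4,5,5-tetramethyl-1,3,2-dioxaborolane) | COc1c(B2OC(C)(C)C(C)(C)O2)cc(B2OC(C)(C)C(C)(C)O2)c(OC)c1OC | intermediate
4 | 4,5,6-trimethoxybenzene-1,3-diol | COc1c(O)cc(O)c(OC)c1OC | intermediate
5 | acetosyringone | CC(=O)c1cc(OC)c(O)c(OC)c1 | starting material
6 | 1-[4-(benzyloxy)-3,5-dimethoxyphenyl]ethanone | CC(=O)c1cc(OC)c(OCc2ccccc2)c(OC)c1 | intermediate
7 | diethyl carbonate | CCOC(=O)OCC | starting material
8 | ethyl 3-[4-(benzyloxy)-3,5-dimethoxyphenyl]-3-oxopropanoate | CCOC(=O)CC(=O)c1cc(OC)c(OCc2ccccc2)c(OC)c1 | intermediate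
9 | 3-[4-(benzyloxy)-3,5-dimethoxyphenyl]-3-oxoprop-1-en-1-one (aroylketene) | O=C=CC(=O)c1cc(OC)c(OCc2ccccc2)c(OC)c1 | intermediate
10 | 1-[4-(benzyloxy)-3,5-dimethoxyphenyl]-3-(2,6-dihydroxy-3,4,5-trimethoxyphenyl)propane-1,3-dione | COc1cc(C(=O)CC(=O)c2c(O)c(OC)c(OC)c(OC)c2O)cc(OC)c1OCc1ccccc1 | intermediate
11 | 2-[4-(benzyloxy)-3,5-dimethoxyphenyl]-5-hydroxy-6,7,8-trimethoxy-4H-chromen-4-one | COc1cc(-c2cc(=O)c3c(O)c(OC)c(OC)c(OC)c3o2)cc(OC)c1OCc1ccccc1 | intermediate
12 | 5,4'-dihydroxy-6,7,8,3',5'-pentamethoxyflavone | COc1cc(-c2cc(=O)c3c(O)c(OC)c(OC)c(OC)c3o2)cc(OC)c1O | target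

Total step count: 7
Longest linear sequence: 5 steps (steps 1, 2, 3, 6, 7)

**Steps most likely to fail**

Step 6.
- Risk: self-condensation of the ketene, or thermal or oxidative breakdown of the resorcinol, may outrun C-acylation. The closure may also be diverted into Pechmann-type lactonisation.
- Fallback: it builds the same diketone stepwise at low temperature and sets out from 4.
- Compound 4 is C-acetylated at its lone C–H with acetic anhydride and BF3·OEt2 (Friedel–Crafts/Fries acylation). Aqueous work-up breaks the boron chelate and gives 1-(2,6-dihydroxy-3,4,5-trimethoxyphenyl)ethanone F1.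
- Commercial 4-benzyloxy-3,5-dimethoxybenzoic acid is converted with oxalyl chloride and catalytic DMF into 4-(benzyloxy)-3,5-dimethoxybenzoyl chloride F2.
- F1 is deprotonated at both hydroxyls and at the methyl group with LiHMDS (4 equiv or more, THF, −78 °C) and C-aroylated at the methyl carbon by F2 (Claisen-type acylation of a polyanion).
- This rejoins the route at 10, now isolated, which is cyclodehydrated to 11 with catalytic p-TsOH in warm toluene.

Step 2.
- Risk: protodebromination, stalling after the first borylation, or Suzuki-type oligomerisation may erode the double coupling.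
- Fallback: it replaces palladium catalysis by halogen–metal exchange and sets out from 2.
- Double bromine–lithium exchange with t-BuLi (4.2 equiv, THF/Et2O, −78 °C) places each lithium next to a coordinating methoxy group. Trapping with B(OMe)3 and mild acidic hydrolysis should then give (4,5,6-trimethoxy-1,3-phenylene)diboronic acid F3.
- F3 is oxidised with buffered H2O2 as in step 3, which rejoins the route at 4.

Step 3.
- Risk: peroxide or air may over-oxidise the freshly released, very electron-rich diphenol, and material may be lost on isolation.
- Fallback: it unveils the diol under reducing conditions and sets out from 2.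
- Double Pd-catalysed C–O cross-coupling (Buchwald–Hartwig etherification) with benzyl alcohol (tBuBrettPhos- or RockPhos-ligated Pd, Cs2CO3, toluene, 90 °C) should give 1,5-bis(benzyloxy)-2,3,4-trimethoxybenzene F4, a bench-stable storage form.
- Hydrogenolysis (H2, Pd/C, EtOAc) with filtration under argon rejoins the route at 4, which can be concentrated directly into the vessel for step 6.

**Further compounds**
F1 | step 6 | 1-(2,6-dihydroxy-3,4,5-trimethoxyphenyl)ethanone | CC(=O)c1c(O)c(OC)c(OC)c(OC)c1O
F2 | step 6 | 4-(benzyloxy)-3,5-dimethoxybenzoyl chloride | COc1cc(C(Cl)=O)cc(OC)c1OCc1ccccc1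
F3 | step 2 | (4,5,6-trimethoxy-1,3-phenylene)diboronic acid | COc1c(B(O)O)cc(B(O)O)c(OC)c1OC
F4 | step 3 | 1,5-bis(benzyloxy)-2,3,4-trimethoxybenzene | COc1c(OCc2ccccc2)cc(OCc2ccccc2)c(OC)c1OC
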